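At early times charge and clock trade against each other. In the summer run, 0.90 M of incoming ligand gives 27.8% of complex with one exchanged at 2.50 h; in the autumn run, 1.8 M gives 28.0% at 1.50 h. The products of charge and time are 135 M·min and 162 M·min, with leaving ligand charged at 0.84 M and 0.60 M, so the trade is a rough one.

| setting | summer | noon | autumn | flask |
|---|---|---|---|---|
| starting complex | 0.30 M | 0.30 M | 0.30 M | 0.30 M |
| incoming ligand | 0.90 M | 0.90 M | 1.8 M | 0.900 M |
| leaving ligand | 0.84 M | 1.3 M | 0.60 M | 0.600 M |
| remark | run made earlier | run made earlier | run made earlier |  |
| time |  |  |  | 20 h |

- summer (time / h: complex with one exchanged / %, complex with two exchanged / %): 2.50: 27.8, 2.7; 8.00: 45.8, 13.0; 12.0: 49.4, 19.8; 20.0: 45.2, 34.8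
- noon (time / h: complex with one exchanged / %, complex with two exchanged / %): 5.00: 38.7, 5.7; 10.0: 49.5, 16.0; 15.0: 48.0, 28.6; 20.0: 43.8, 34.9
- autumn (time / h: complex with one exchanged / %, complex with two exchanged / %): 1.50: 28.0, 3.1; 4.00: 48.4, 15.2; 8.00: 45.5, 35.7; 20.0: 17.1, 72.9

(standard deviation of a reading: 1 percentage point)

- the analysis behind the earlier runs scatters by 1 percentage point, standard deviation

- equivalents of incoming ligand to starting complex, everything else as given, that leave most complex with one exchanged at 20 h
- the amount of complex with one exchanged then, in percent of the starting complex charged
- the amount of complex with one exchanged with the amounts as given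

So my rule of thumb treats each exchange as pseudo-first-order in its complex, with the clock counted in ligand dose, mean [incoming ligand] times time. The summer readings top out near 12.0 h, when 0.267 M of ligand has gone, counting one per one-exchanged complex and two per two-exchanged complex. I replace the curve by its mean, the charge minus half of that, and get 552 M·min, the peak dose.

To peak at 20 h, a flask needs a mean of 0.460 M, so a charge of 0.593 M, or 1.98 equiv, with a peak read near 49.4%. For the flask as charged, I take the summer reading of 45.2%. The mean is a fair stand-in while spent ligand over charge stays well below one: that ratio is 0.297 in summer and 0.450 at my charge. At one, the charge only just covers the peak.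

The forecast says 1.9 equiv, 50% and 44.5%, holding that “the time-integrated incoming ligand must match summer”, at about 8 M·h. My own reckoning differs from it, with 1.98 equiv, 49.4% and 45.2%.

The flask gives 2.04 equiv, 48.0% and 43.6%.

    leaving ligand + complex with two exchanged → side product B (k = 0.130 L mol⁻¹ h⁻¹)
    leaving ligand → by-product carried off (k = 4.40 h⁻¹)
    starting complex + complex with two exchanged → side product A (k = 0.220 L mol⁻¹ h⁻¹)
    starting complex + incoming ligand ⇌ leaving ligand + complex with one exchanged (K = 2.40, k = 0.150 L mol⁻¹ h⁻¹)
    complex with one exchanged + incoming ligand ⇌ leaving ligand + complex with two exchanged (K = 1.10, k = 0.0780 L mol⁻¹ h⁻¹)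

The mean of the first and last [incoming ligand] gives the flask a dose of 857 M·min at 20 h, past the peak dose, and at that time complex with one exchanged is made at 0.484 of the rate it is used, each step taken net. A neighbouring flask, with a quarter of the starting complex, reaches 1020 M·min by the same mean and holds 39.1% at 20 h. The flask is not at rest: by 200 h, complex with two exchanged goes from 34.9% to 82.3%, side product A from 10.4% to 17.0%, and complex with one exchanged from 43.6% to 0.275%.

The numbers in the tables stem from a simulated flask with constants of no real substance.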